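**Retrosynthetic overview**

1. The target is traced back to the spiro acyl-trione without prenyl groups; the two prenyl groups go on last at the only free ring CH2.
2. The trione ring is opened by two Claisen disconnections: an intramolecular closure onto an ester, and before it the key intermolecular Claisen condensation of the dianion of 5-methylhexane-2,4-dione with a bridged γ-lactone ester. The lactone marks the carbonyl that is cis to the C4 oxygen, which fixes the spiro centre.
3. The lactone ester comes from a trans-fused hydrindanone carrying a geminal diester: equatorial methyl addition at C4 with lactonisation, and methyl addition at C1.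
4. The cyclohexane ring comes from malonate annulation of a trans-2,3-disubstituted cyclopentanone (Michael addition, allylic chlorination, intramolecular alkylation).
5. The cyclopentanone comes from Dieckmann closure of an adipate made by rhodium-catalysed asymmetric 1,4-addition. Ring order: cyclopentane, cyclohexane, lactone bridge, trione ring.

Assumption: bicyclic compounds are named with octahydroindene numbering (C1 to C7a), each compound is drawn as one tautomer, and diethyl methylidenepropanedioate is taken as the commercial stabilised monomer.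

**Route**

Step 1
Reactants: 1 tert-butyl prop-2-enoate; 2 methyl pent-4-enoate
Product: 3 1-tert-butyl 6-methyl (2E)-hex-2-enedioate
Conditions: second-generation Grubbs catalyst (2 mol %), CH2Cl2, 40 °C, 1 in threefold excess
Reagents that add atoms: none
Why: Cross-metathesis of an electron-poor acrylate with a terminal alkene gives the (E)-enoate selectively and releases ethene.

Step 2
Reactants: 3 1-tert-butyl 6-methyl (2E)-hex-2-enedioate; 4 4,4,5,5-tetramethyl-2-(prop-1-en-2-yl)-1,3,2-dioxaborolane
Product: 5 1-tert-butyl 6-methyl (3S)-3-(prop-1-en-2-yl)hexanedioate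
Conditions: [RhCl(cod)]2 (1.5 mol %), (R)-BINAP (3.3 mol %), KOH (10 mol %), dioxane/H2O 10:1, 60 °C
Reagents that add atoms: none
Why: Rhodium-catalysed asymmetric 1,4-addition (Hayashi–Miyaura reaction) to the (E)-enoate, in which the (R)-BINAP complex is expected to deliver the alkenyl group to the Si face of C3 and so set the 3S centre that becomes ring-fusion carbon C3a.

Step 3
Reactants: 5 1-tert-butyl 6-methyl (3S)-3-(prop-1-en-2-yl)hexanedioate
Product: 6 tert-butyl (1R,5S)-2-oxo-5-(prop-1-en-2-yl)cyclopentane-1-carboxylate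
Conditions: KOtBu (1.1 equiv), THF, 0 °C to rt; AcOH
Reagents that add atoms: none
Why: Dieckmann condensation in which only the enolate next to the tert-butyl ester can close onto the electrophilic methyl ester, so the β-keto ester carbon lies next to the stereocentre and its epimerisable centre settles trans.

Step 4
Reactants: 6 tert-butyl (1R,5S)-2-oxo-5-(prop-1-en-2-yl)cyclopentane-1-carboxylate; 7 diethyl methylidenepropanedioate
Product: 8 tert-butyl (1S,5R)-1-[3-ethoxy-2-(ethoxycarbonyl)-3-oxopropyl]-2-oxo-5-(prop-1-en-2-yl)cyclopentane-1-carboxylate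
Conditions: DBU (5 mol %), THF, 0 °C
Reagents that add atoms: none
Why: Intermolecular Michael addition of the β-keto ester, at its only acidic carbon and anti to the isopropenyl group, to the highly electrophilic methylidenemalonate.

Step 5
Reactants: 8 tert-butyl (1S,5R)-1-[3-ethoxy-2-(ethoxycarbonyl)-3-oxopropyl]-2-oxo-5-(prop-1-en-2-yl)cyclopentane-1-carboxylate
Product: 10 diethyl 2-{[(1R,5S)-2-oxo-5-(prop-1-en-2-yl)cyclopentyl]methyl}propanedioate, via keto acid 9 (not isolated)
Conditions: 85% aq. H3PO4, toluene, rt then 60 °C; DBU (5 mol %), CH2Cl2, rt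
Reagents that add atoms: none
Why: Mild acidolysis of the tert-butyl ester and decarboxylation of the β-keto acid leave an epimerisable α-carbon that equilibrates to the trans-2,3-disubstituted cyclopentanone (thermodynamic control).

Step 6
Reactants: 10 diethyl 2-{[(1R,5S)-2-oxo-5-(prop-1-en-2-yl)cyclopentyl]methyl}propanedioate
Product: 11 diethyl 2-{[(1R,5S)-5-(3-chloroprop-1-en-2-yl)-2-oxocyclopentyl]methyl}propanedioate
Conditions: Ca(OCl)2 (0.6 equiv), solid CO2, CH2Cl2/H2O, 0 °C
Reagents that add atoms: calcium hypochlorite (source of HOCl), [Ca+2].[O-]Cl.[O-]Cl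
Why: Ene-type allylic chlorination by hypochlorous acid attacks only the electron-rich 1,1-disubstituted alkene and gives the transposed allylic chloride, while ketone and malonate are not enolised at this pH.

Step 7
Reactants: 11 diethyl 2-{[(1R,5S)-5-(3-chloroprop-1-en-2-yl)-2-oxocyclopentyl]methyl}propanedioate
Product: 12 diethyl (3aS,7aR)-4-methylidene-1-oxooctahydro-6H-indene-6,6-dicarboxylate
Conditions: K2CO3 (1.5 equiv), NaI (10 mol %), acetone, rt
Reagents that add atoms: none
Why: Intramolecular malonate alkylation (SN2 and SN2' give the same product) closes the cyclohexane ring with a base too weak to enolise the ketone, so the trans ring fusion from step 5 is kept.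

Step 8
Reactants: 12 diethyl (3aS,7aR)-4-methylidene-1-oxooctahydro-6H-indene-6,6-dicarboxylate
Product: 13 diethyl (1S,3aS,7aR)-1-hydroxy-1-methyl-4-methylideneoctahydro-6H-indene-6,6-dicarboxylate
Conditions: MeTi(OiPr)3 (2 equiv), Et2O, −30 °C to rt; H2O
Reagents that add atoms: methyltitanium triisopropoxide, C[Ti](OC(C)C)(OC(C)C)OC(C)C
Why: Chemoselective 1,2-addition of the bulky methyltitanium reagent to the ketone (esters untouched) from the face syn to H-7a, away from the axial hydrogens at C3a and C7, gives the 1S carbinol with OH cis to C7.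

Step 9
Reactants: 13 diethyl (1S,3aS,7aR)-1-hydroxy-1-methyl-4-methylideneoctahydro-6H-indene-6,6-dicarboxylate
Product: 14 diethyl (1S,3aS,7aR)-1-hydroxy-1-methyl-4-oxooctahydro-6H-indene-6,6-dicarboxylate
Conditions: O3, CH2Cl2/MeOH, −78 °C; Me2S
Reagents that add atoms: ozone, [O-][O+]=O
Why: Ozonolysis of the exocyclic methylene with reductive work-up gives the cyclohexanone without touching any stereocentre.

Step 10
Reactants: 14 diethyl (1S,3aS,7aR)-1-hydroxy-1-methyl-4-oxooctahydro-6H-indene-6,6-dicarboxylate
Product: 16 bridged lactone ester (4,6-lactone of (1S,3aS,4R,6R,7aR)-6-(ethoxycarbonyl)-1,4-dihydroxy-1,4-dimethyloctahydroindene-6-carboxylic acid), via diol diester 15 (not isolated)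
Conditions: MeMgBr (3.5 equiv), CeCl3 (3.5 equiv), THF, −78 °C; H2O; then DBU (20 mol %), toluene, 60 °C
Reagents that add atoms: methylmagnesium bromide, C[Mg]Br
Why: Cerium-mediated Grignard addition occurs equatorially because the axial ester at C6 blocks the axial path, giving the axial 4R alcohol, which alone can lactonise onto the cis-axial ester and so differentiates the two carboxyl groups and fixes the future spiro centre.

Step 11
Reactants: 16 bridged lactone ester; 17 5-methylhexane-2,4-dione
Product: 18 ethyl (1S,3aS,4R,6S,7aR)-1,4-dihydroxy-1,4-dimethyl-6-(6-methyl-3,5-dioxoheptanoyl)octahydro-1H-indene-6-carboxylate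
Conditions: 17 (4 equiv), LiN(iPr)2 (8 equiv), THF, 0 °C; 16, −78 to −20 °C; AcOH
Reagents that add atoms: none
Why: Crossed Claisen condensation (acylation of a 1,3-diketone dianion at its terminal carbon), in which the strained γ-lactone is expected to be far more electrophilic than the equatorial neopentyl-type ethyl ester, so the chain is attached only to the axial carbonyl and the C4 hydroxyl is released.

Step 12
Reactants: 18 ethyl (1S,3aS,4R,6S,7aR)-1,4-dihydroxy-1,4-dimethyl-6-(6-methyl-3,5-dioxoheptanoyl)octahydro-1H-indene-6-carboxylate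
Product: 19 spiro trione (5-hydroxy-6-(2-methylpropanoyl)cyclohex-5-ene-1,3-dione whose C2 is C6 of (1S,3aS,4R,6S,7aR)-1,4-dihydroxy-1,4-dimethyloctahydroindene; the C3 carbonyl next to the ring CH2 is cis to 4-OH)
Conditions: NaOEt (4 equiv), EtOH, 78 °C; 1 M HCl
Reagents that add atoms: none
Why: Intramolecular Claisen (Dieckmann-type) condensation of the central carbon of the 1,3-diketone unit onto the remaining ester closes the six-membered trione ring under thermodynamic control, driven by the very acidic 2-acyl-1,3-dione product.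

Step 13
Reactants: 19 spiro trione; 20 1-bromo-3-methylbut-2-ene
Product: 21 target CNP0273836.6 (19 carrying two 3-methylbut-2-en-1-yl groups on C4 of the trione ring)
Conditions: KOH (3 equiv), H2O, 0 °C; 20 (2.5 equiv), 0 °C to rt
Reagents that add atoms: none
Why: Double C-alkylation of the only remaining ring CH2 of the β-triketone (aqueous base favours C- over O-alkylation) installs the geminal prenyl groups and creates no new stereocentre.

**Compound list**

1 | tert-butyl prop-2-enoate | C=CC(=O)OC(C)(C)C | starting material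
2 | methyl pent-4-enoate | C=CCCC(=O)OC | starting material
3 | 1-tert-butyl 6-methyl (2E)-hex-2-enedioate | CC(C)(C)OC(=O)/C=C/CCC(=O)OC | intermediate
4 | 4,4,5,5-tetramethyl-2-(prop-1-en-2-yl)-1,3,2-dioxaborolane | CC(=C)B1OC(C)(C)C(C)(C)O1 | starting material
5 | 1-tert-butyl 6-methyl (3S)-3-(prop-1-en-2-yl)hexanedioate | CC(C)(C)OC(=O)C[C@H](CCC(=O)OC)C(C)=C | intermediate
6 | tert-butyl (1R,5S)-2-oxo-5-(prop-1-en-2-yl)cyclopentane-1-carboxylate | CC(C)(C)OC(=O)[C@H]1C(=O)CC[C@@H]1C(C)=C | intermediate
7 | diethyl methylidenepropanedioate | C=C(C(=O)OCC)C(=O)OCC | starting material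
8 | tert-butyl (1S,5R)-1-[3-ethoxy-2-(ethoxycarbonyl)-3-oxopropyl]-2-oxo-5-(prop-1-en-2-yl)cyclopentane-1-carboxylate | CCOC(=O)C(C(=O)OCC)C[C@@]1(C(=O)OC(C)(C)C)C(=O)CC[C@@H]1C(C)=C | intermediate
9 | (1S,5R)-1-[3-ethoxy-2-(ethoxycarbonyl)-3-oxopropyl]-2-oxo-5-(prop-1-en-2-yl)cyclopentane-1-carboxylic acid | CCOC(=O)C(C(=O)OCC)C[C@@]1(C(O)=O)C(=O)CC[C@@H]1C(C)=C | intermediate
10 | diethyl 2-{[(1R,5S)-2-oxo-5-(prop-1-en-2-yl)cyclopentyl]methyl}propanedioate | CCOC(=O)C(C(=O)OCC)C[C@H]1C(=O)CC[C@@H]1C(C)=C | intermediate
11 | diethyl 2-{[(1R,5S)-5-(3-chloroprop-1-en-2-yl)-2-oxocyclopentyl]methyl}propanedioate | CCOC(=O)C(C(=O)OCC)C[C@H]1C(=O)CC[C@@H]1C(=C)CCl | intermediate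
12 | diethyl (3aS,7aR)-4-methylidene-1-oxooctahydro-6H-indene-6,6-dicarboxylate (trans-fused) | CCOC(=O)C1(C(=O)OCC)C[C@H]2C(=O)CC[C@@H]2C(=C)C1 | intermediate
13 | diethyl (1S,3aS,7aR)-1-hydroxy-1-methyl-4-methylideneoctahydro-6H-indene-6,6-dicarboxylate | CCOC(=O)C1(C(=O)OCC)C[C@H]2[C@@](C)(O)CC[C@@H]2C(=C)C1 | intermediate
14 | diethyl (1S,3aS,7aR)-1-hydroxy-1-methyl-4-oxooctahydro-6H-indene-6,6-dicarboxylate | CCOC(=O)C1(C(=O)OCC)C[C@H]2[C@@](C)(O)CC[C@@H]2C(=O)C1 | intermediate
15 | diethyl (1S,3aS,4R,7aR)-1,4-dihydroxy-1,4-dimethyloctahydro-6H-indene-6,6-dicarboxylate | CCOC(=O)C1(C(=O)OCC)C[C@H]2[C@@](C)(O)CC[C@@H]2[C@](C)(O)C1 | intermediate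
16 | bridged lactone ester: 4,6-lactone of (1S,3aS,4R,6R,7aR)-6-(ethoxycarbonyl)-1,4-dihydroxy-1,4-dimethyloctahydroindene-6-carboxylic acid (lactone carbonyl axial, ester equatorial) | CCOC(=O)[C@@]12C[C@H]3[C@@](C)(O)CC[C@@H]3[C@@](C)(C1)OC2=O | intermediate
17 | 5-methylhexane-2,4-dione | CC(=O)CC(=O)C(C)C | starting material
18 | ethyl (1S,3aS,4R,6S,7aR)-1,4-dihydroxy-1,4-dimethyl-6-(6-methyl-3,5-dioxoheptanoyl)octahydro-1H-indene-6-carboxylate | CCOC(=O)[C@@]1(C(=O)CC(=O)CC(=O)C(C)C)C[C@H]2[C@@](C)(O)CC[C@@H]2[C@](C)(O)C1 | intermediate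
19 | spiro trione: 5-hydroxy-6-(2-methylpropanoyl)cyclohex-5-ene-1,3-dione spiro-fused through its C2 to C6 (6S) of (1S,3aS,4R,7aR)-1,4-dihydroxy-1,4-dimethyloctahydroindene | C1C(=O)[C@@]2(C[C@@H]3[C@H](CC[C@]3(C)O)[C@](C)(O)C2)C(=O)C(C(=O)C(C)C)=C1O | intermediate
20 | 1-bromo-3-methylbut-2-ene | CC(C)=CCBr | starting material
21 | CNP0273836.6 (19 with two 3-methylbut-2-en-1-yl groups on C4 of the trione ring) | CC(C)=CCC1(CC=C(C)C)C(=O)[C@@]2(C[C@@H]3[C@H](CC[C@]3(C)O)[C@](C)(O)C2)C(=O)C(C(=O)C(C)C)=C1O | target

**Totals**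

Total step count: 13. Longest linear sequence: 13 steps (from 1 and 2 to 21).

**Steps most likely to fail, each with a fallback**

Step 11 (lactone versus ester selectivity in the intermolecular Claisen, and with it the hindered ring closure of step 12). If the dianion of 17 does not discriminate between the lactone and the ester of 16, or if 18 does not close, the order of the two Claisen events is reversed. Compound 16 is saponified (KOH, aqueous EtOH, 60 °C) and re-lactonised on acidification to the lactone acid F3. This is activated with 1,1'-carbonyldiimidazole as the acyl imidazolide F4, which C-acylates the magnesium enolate of 17 (MgCl2, Et3N, MeCN) at its central carbon to give the triacylmethane F5. Excess LiN(iPr)2 in THF then forms the terminal methyl-ketone carbanion, which attacks the lactone carbonyl intramolecularly and gives 19 directly. The route is rejoined at 19, and steps 11 and 12 are bypassed.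

Step 13 (C- versus O-alkylation and incomplete geminal dialkylation). If prenyl bromide gives mainly O-prenyl ethers or stops after one alkylation, the prenyl groups are introduced one at a time from 19 by palladium-catalysed allylic alkylation (Tsuji–Trost) with methyl 3-methylbut-2-en-1-yl carbonate and Pd(PPh3)4 in THF. The first cycle gives the mono-prenyl trione F6 and a second cycle gives 21. Any O-prenyl enol ether is re-ionised by the zerovalent palladium catalyst and converges on the C-alkylated product. The route is rejoined at 21.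

Step 6 (chemoselectivity of the hypochlorous acid chlorination in the presence of the malonate C–H and the ketone). If chlorination of 10 is unselective, 10 is instead oxidised at the allylic methyl group with SeO2 (cat.) and tBuOOH in CH2Cl2 to the allylic alcohol F1, which is converted with methyl chloroformate and pyridine into the allylic methyl carbonate F2. Pd(PPh3)4 in THF ionises the carbonate to a π-allyl complex of divalent palladium, which the malonate captures under neutral conditions (Tsuji–Trost cyclisation) to give 12, where the route is rejoined.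

**Further compounds**

F1 | step 6 | diethyl 2-{[(1R,5S)-5-(3-hydroxyprop-1-en-2-yl)-2-oxocyclopentyl]methyl}propanedioate | CCOC(=O)C(C(=O)OCC)C[C@H]1C(=O)CC[C@@H]1C(=C)CO
F2 | step 6 | diethyl 2-{[(1R,5S)-5-{3-[(methoxycarbonyl)oxy]prop-1-en-2-yl}-2-oxocyclopentyl]methyl}propanedioate | CCOC(=O)C(C(=O)OCC)C[C@H]1C(=O)CC[C@@H]1C(=C)COC(=O)OC
F3 | step 11 | lactone acid: 4,6-lactone of (1S,3aS,4R,6R,7aR)-1,4-dihydroxy-1,4-dimethyloctahydroindene-6,6-dicarboxylic acid (free CO2H equatorial) | OC(=O)[C@@]12C[C@H]3[C@@](C)(O)CC[C@@H]3[C@@](C)(C1)OC2=O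
F4 | step 11 | acyl imidazolide of the lactone acid (1H-imidazol-1-yl ketone at C6) | O=C(n4ccnc4)[C@@]12C[C@H]3[C@@](C)(O)CC[C@@H]3[C@@](C)(C1)OC2=O
F5 | step 11 | triacylmethane: 5-methylhexane-2,4-dione acylated at C3 by the C6 carbonyl of the lactone acid | CC(=O)C(C(=O)C(C)C)C(=O)[C@@]12C[C@H]3[C@@](C)(O)CC[C@@H]3[C@@](C)(C1)OC2=O
F6 | step 13 | mono-prenyl trione (19 with one 3-methylbut-2-en-1-yl group on C4 of the trione ring, epimerisable there) | CC(C)=CCC1C(=O)[C@@]2(C[C@@H]3[C@H](CC[C@]3(C)O)[C@](C)(O)C2)C(=O)C(C(=O)C(C)C)=C1O
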